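**Retrosynthetic overview**

1. Amaurone A ⇒ (desilylation) ⇒ side chain cut at Cb–CH3 (Negishi) and Cb–Cc (Stille): ring dibromo-olefin 23 + pyranone dienylstannane 36; the pyranone ring is closed separately by lactonisation of a 3,5-diketo ester (step 17).
2. 23 ⇒ ring aldehyde ⇒ β-face oxygenation of cis-diene 14: singlet-oxygen [4+2] (C3–O, C6–O), O–O reduction, C6 silylation, OH-directed dihydroxylation (C4–O, C5–O); C4 is then the only free secondary OH and takes the acetate.
3. 14 ⇒ C1–C2 disconnection: disrotatory 6π-electrocyclisation of the (2E,4Z,6E)-trienoyl imide 13, which closes the carbocycle (the only ring formed on the main line) and sets C1/C2.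
4. Feature used: ring C3(Me)–C4–C5(Me)–C6 carry four oxygens on one face while C1 (side chain) and C2 (CHMe) carry cis carbon groups on the other, the oxidation imprint of a cis-5,6-disubstituted 1,3-dimethylcyclohexa-1,3-diene.
5. 13 ⇒ Horner–Wadsworth–Emmons reaction of the Z-dienal from dienol 6 (Suzuki coupling of Z-iodoallyl alcohol 3 with Z-butenylboronate 5) with the oxazolidinone phosphonate 11.

Key step: step 7

Remark (numbering): ring atoms are C1 (side-chain carbon), C2 (CHMe), C3/C5 (C(Me)OH), C4 (CHOAc), C6 (CHOH); α is the ring face of the C1 and C2 substituents, β the opposite face; chain atoms Ca to Cf run from the ring to the pyranone.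

Remark (assumption): the carboxyl end of the triene is carried as the imide of (R)-4-benzyl-oxazolidin-2-one and not as a methyl ester, because a monodentate ester gives a Lewis acid neither a defined geometry nor a rate advantage over the uncatalysed closure; the imide leaves in the reduction that an ester would need anyway.

Remark: 34 and 35 are diastereomer mixtures at two sp3 centres that disappear in step 22; all polyenes are handled in the dark.

**Route**

Step 1
Reactants: 1 prop-2-yn-1-ol
Product: 3 (2Z)-3-iodo-2-methylprop-2-en-1-ol, via chelated vinylmagnesium alkoxide 2 (not isolated)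
Conditions: MeMgBr (3 equiv), CuI (10 mol%), Et2O/THF, −10 °C to rt; then I2, −78 °C to rt; dilute aq. HCl work-up
Reagents that add atoms: methylmagnesium bromide, C[Mg]Br; iodine, II
Why: Copper-catalysed anti-carbomagnesiation of the propargylic alkoxide places methyl on C2 and magnesium on C3 cis to CH2O (five-membered chelate), and iodinolysis with retention gives the Z-iodide.

Step 2
Reactants: 4 but-2-yne
Product: 5 2-[(2Z)-but-2-en-2-yl]-4,4,5,5-tetramethyl-1,3,2-dioxaborolane
Conditions: pinacolborane, Cp2Zr(H)Cl (5 mol%), Et3N (10 mol%), neat, sealed tube, 60 °C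
Reagents that add atoms: pinacolborane, [H]B1OC(C)(C)C(C)(C)O1
Why: Zirconium-catalysed hydroboration of the symmetrical alkyne is a syn addition of H and B, which fixes the Z geometry (methyl groups cis).

Step 3
Reactants: 3 (2Z)-3-iodo-2-methylprop-2-en-1-ol; 5 2-[(2Z)-but-2-en-2-yl]-4,4,5,5-tetramethyl-1,3,2-dioxaborolane
Product: 6 (2Z,4E)-2,4-dimethylhexa-2,4-dien-1-ol
Conditions: Pd(PPh3)4 (5 mol%), 2 M aq. NaOH, THF, 50 °C, degassed
Reagents that add atoms: none
Why: Suzuki–Miyaura coupling proceeds with retention at both alkenyl partners, so the Z-iodide and the Z-boronate should give the 2Z,4E-dienol; the free hydroxyl is tolerated.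

Step 4
Reactants: 7 (4R)-4-benzyl-1,3-oxazolidin-2-one; 8 bromoacetyl bromide
Product: 10 (4R)-4-benzyl-3-(bromoacetyl)-1,3-oxazolidin-2-one, via N-lithio oxazolidinone 9 (not isolated)
Conditions: n-BuLi, THF, −78 °C; then 8, −78 to 0 °C
Reagents that add atoms: none
Why: N-Acylation of the lithiated carbamate; the acyl bromide is far more electrophilic than the alkyl bromide.

Step 5
Reactants: 10 (4R)-4-benzyl-3-(bromoacetyl)-1,3-oxazolidin-2-one
Product: 11 diethyl {2-[(4R)-4-benzyl-2-oxo-1,3-oxazolidin-3-yl]-2-oxoethyl}phosphonate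
Conditions: P(OEt)3 (neat), 60–80 °C; volatiles removed in vacuo
Reagents that add atoms: triethyl phosphite, CCOP(OCC)OCC
Why: Michaelis–Arbuzov reaction of the activated α-bromo imide gives the stabilised phosphonate.

Step 6
Reactants: 6 (2Z,4E)-2,4-dimethylhexa-2,4-dien-1-ol; 11 diethyl {2-[(4R)-4-benzyl-2-oxo-1,3-oxazolidin-3-yl]-2-oxoethyl}phosphonate
Product: 13 (4R)-4-benzyl-3-[(2E,4Z,6E)-4,6-dimethylocta-2,4,6-trienoyl]-1,3-oxazolidin-2-one, via (2Z,4E)-2,4-dimethylhexa-2,4-dienal 12 (not isolated)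
Conditions: MnO2, CH2Cl2, 0 °C to rt, filtration; then 11, LiCl, iPr2NEt, MeCN, 0 °C; work-up and chromatography below 10 °C, used at once
Reagents that add atoms: none
Why: Allylic oxidation with MnO2 leaves the Z-enal geometry untouched, and the Horner–Wadsworth–Emmons reaction under mild LiCl/amine conditions should form the new C2=C3 bond E without isomerising the Z-dienal.

Step 7
Reactants: 13 (4R)-4-benzyl-3-[(2E,4Z,6E)-4,6-dimethylocta-2,4,6-trienoyl]-1,3-oxazolidin-2-one
Product: 14 (4R)-4-benzyl-3-[(1S,6S)-3,5,6-trimethylcyclohexa-2,4-diene-1-carbonyl]-1,3-oxazolidin-2-one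
Conditions: MgBr2·OEt2 (1.5 equiv), CH2Cl2, −20 °C to rt (1,2-dichloroethane, 50 °C only if closure is slow), argon, dark; aq. NaHCO3 work-up
Reagents that add atoms: none
Why: Proposed new method: the magnesium-chelated imide holds both carbonyls syn and the enoyl unit s-cis, and the helical s-cis,s-cis triene then closes by a thermally allowed disrotatory 6π-electrocyclisation that forms the C1–C2 σ-bond. The closest known reactions are the racemic thermal 6π closure of E,Z,E-trienes and the chelate-controlled Cα-face selection of N-enoyl oxazolidinones in Lewis-acid-promoted Diels–Alder reactions; their combination for a torquoselective 6π closure is without precedent. Ring closure mode: the six-membered carbocycle forms by bonding of the two triene termini (C2 and C7 of the trienoyl chain) in a disrotatory sense. The cis relationship of C1 and C2 follows from disrotation of the two E termini, whose outside groups (acyl and methyl) end on the same face. The absolute sense (1S,6S) requires C7 to bond to the Cα-Re face, which in the chelate is the face remote from the (R)-benzyl group. The step needs torquoselectivity and geometric integrity of the 4Z alkene; the benzyl group is meant to secure the first and the mild, non-alkylating Lewis acid the second.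

Step 8
Reactants: 14 (4R)-4-benzyl-3-[(1S,6S)-3,5,6-trimethylcyclohexa-2,4-diene-1-carbonyl]-1,3-oxazolidin-2-one
Product: 15 (4R)-4-benzyl-3-[3β,6β-epidioxy-2α,3α,5-trimethylcyclohex-4-ene-1α-carbonyl]-1,3-oxazolidin-2-one
Conditions: O2, tetraphenylporphyrin (cat.), visible light, CH2Cl2, −20 °C
Reagents that add atoms: oxygen, O=O
Why: Singlet-oxygen [4+2] cycloaddition to the s-cis ring diene; the α face is blocked by the cis acyl and methyl groups on C1/C2, so both C–O bonds (C3 and C6) should form on the β face.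

Step 9
Reactants: 15 (4R)-4-benzyl-3-[3β,6β-epidioxy-2α,3α,5-trimethylcyclohex-4-ene-1α-carbonyl]-1,3-oxazolidin-2-one
Product: 16 (4R)-4-benzyl-3-[3β,6β-dihydroxy-2α,3α,5-trimethylcyclohex-4-ene-1α-carbonyl]-1,3-oxazolidin-2-one
Conditions: Zn dust, AcOH, CH2Cl2, 0 °C to rt
Reagents that add atoms: none
Why: Reductive cleavage of the O–O bond leaves both C–O bonds untouched, so the cis-3,6-diol keeps the β configuration set in step 8.

Step 10
Reactants: 16 (4R)-4-benzyl-3-[3β,6β-dihydroxy-2α,3α,5-trimethylcyclohex-4-ene-1α-carbonyl]-1,3-oxazolidin-2-one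
Product: 17 (4R)-4-benzyl-3-[6β-(tert-butyldimethylsilyloxy)-3β-hydroxy-2α,3α,5-trimethylcyclohex-4-ene-1α-carbonyl]-1,3-oxazolidin-2-one
Conditions: TBSOTf (1.05 equiv), 2,6-lutidine, CH2Cl2, −78 °C
Reagents that add atoms: tert-butyldimethylsilyl trifluoromethanesulfonate, CC(C)(C)[Si](C)(C)OS(=O)(=O)C(F)(F)F
Why: At low temperature the silyl triflate reacts with the secondary allylic C6–OH much faster than with the tertiary C3–OH, which marks C6–O before the C4 oxygen exists.

Step 11
Reactants: 17 (4R)-4-benzyl-3-[6β-(tert-butyldimethylsilyloxy)-3β-hydroxy-2α,3α,5-trimethylcyclohex-4-ene-1α-carbonyl]-1,3-oxazolidin-2-one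
Product: 19 (4R)-4-benzyl-3-[6β-(tert-butyldimethylsilyloxy)-3β,4β,5β-trihydroxy-2α,3α,5α-trimethylcyclohexane-1α-carbonyl]-1,3-oxazolidin-2-one, via osmate ester TMEDA complex 18 (not isolated)
Conditions: OsO4 (1.05 equiv), TMEDA (1.1 equiv), CH2Cl2, −78 °C; then aq. Na2SO3, THF, rt to 40 °C
Reagents that add atoms: osmium tetroxide, O=[Os](=O)(=O)=O
Why: Hydrogen-bond-directed syn-dihydroxylation: the OsO4·TMEDA complex is held by the pseudoaxial tertiary C3–OH and should add to the β face of C4=C5, the α face being screened by the axial C2 methyl, so C4–O and C5–O end cis to C3–OH and C6–O.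

Step 12
Reactants: 19 (4R)-4-benzyl-3-[6β-(tert-butyldimethylsilyloxy)-3β,4β,5β-trihydroxy-2α,3α,5α-trimethylcyclohexane-1α-carbonyl]-1,3-oxazolidin-2-one
Product: 20 [6β-(tert-butyldimethylsilyloxy)-3β,4β,5β-trihydroxy-2α,3α,5α-trimethylcyclohexan-1α-yl]methanol
Conditions: LiBH4, MeOH (2 equiv), THF, 0 °C to rt
Reagents that add atoms: none
Why: Hydride reduction of the exocyclic imide carbonyl releases the recoverable auxiliary and gives the primary alcohol without touching the silyl ether or any stereocentre.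

Step 13
Reactants: 20 [6β-(tert-butyldimethylsilyloxy)-3β,4β,5β-trihydroxy-2α,3α,5α-trimethylcyclohexan-1α-yl]methanol
Product: 21 6β-(tert-butyldimethylsilyloxy)-3β,4β,5β-trihydroxy-2α,3α,5α-trimethylcyclohexane-1α-carbaldehyde
Conditions: TEMPO (10 mol%), KBr (10 mol%), NaOCl (1.1 equiv), CH2Cl2/aq. NaHCO3, 0 °C
Reagents that add atoms: none
Why: Oxoammonium (TEMPO/bleach) oxidation is selective for the primary alcohol over the C4 carbinol, which lies between two quaternary carbons; the equatorial C1 formyl group is the thermodynamically preferred epimer.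

Step 14
Reactants: 21 6β-(tert-butyldimethylsilyloxy)-3β,4β,5β-trihydroxy-2α,3α,5α-trimethylcyclohexane-1α-carbaldehyde
Product: 22 4β-acetoxy-6β-(tert-butyldimethylsilyloxy)-3β,5β-dihydroxy-2α,3α,5α-trimethylcyclohexane-1α-carbaldehyde
Conditions: Ac2O, pyridine, DMAP (cat.), CH2Cl2, 0 °C to rt
Reagents that add atoms: acetic anhydride, CC(=O)OC(C)=O
Why: C4–OH is the only free secondary hydroxyl (C6 is silylated, and tertiary C3/C5–OH do not acylate under these conditions), so the acetate should go on regiospecifically.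

Step 15
Reactants: 22 4β-acetoxy-6β-(tert-butyldimethylsilyloxy)-3β,5β-dihydroxy-2α,3α,5α-trimethylcyclohexane-1α-carbaldehyde
Product: 23 4β-acetoxy-6β-(tert-butyldimethylsilyloxy)-1α-(2,2-dibromoethenyl)-2α,3α,5α-trimethylcyclohexane-3β,5β-diol
Conditions: CBr4, PPh3, Zn dust, CH2Cl2, rt (ylide pre-formed); then 22, 0 °C to rt
Reagents that add atoms: carbon tetrabromide, BrC(Br)(Br)Br
Why: Wittig-type dibromomethylenation (first stage of the Corey–Fuchs sequence) under neutral conditions; zinc as halogen scavenger avoids Ph3PBr2, which could attack the tertiary alcohols.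

Step 16
Reactants: 24 methyl 2-methyl-3-oxopentanoate; 25 N-methoxy-N-methylpropanamide
Product: 27 methyl 2,4-dimethyl-3,5-dioxoheptanoate, via sodium lithium dienolate 26 (not isolated)
Conditions: NaH, THF, 0 °C; n-BuLi, 0 °C; then 25, 0 °C to rt; aq. HCl work-up
Reagents that add atoms: none
Why: Claisen-type γ-acylation of the β-keto ester dianion; the stable tetrahedral adduct of the N-methoxy-N-methyl amide prevents over-addition and proton transfer from the product.

Step 17
Reactants: 27 methyl 2,4-dimethyl-3,5-dioxoheptanoate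
Product: 28 6-ethyl-4-hydroxy-3,5-dimethyl-2H-pyran-2-one
Conditions: DBU, toluene, reflux
Reagents that add atoms: none
Why: Base-mediated enol lactonisation of the 3,5-diketo ester (acyl substitution with loss of methanol) closes the pyranone ring.

Step 18
Reactants: 28 6-ethyl-4-hydroxy-3,5-dimethyl-2H-pyran-2-one
Product: 30 2-ethyl-6-methoxy-3,5-dimethyl-4H-pyran-4-one, via 4-hydroxy-2-methoxypyrylium triflate 29 (not isolated)
Conditions: MeOTf, CH2Cl2, rt; then aq. NaHCO3
Reagents that add atoms: methyl trifluoromethanesulfonate, COS(=O)(=O)C(F)(F)F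
Why: The hard methylating agent alkylates the most basic oxygen (the lactone carbonyl), and loss of the 4-OH proton from the pyrylium salt gives the 2-methoxy-γ-pyranone regioisomer.

Step 19
Reactants: 1 prop-2-yn-1-ol
Product: 31 (2E)-3-(tributylstannyl)prop-2-en-1-ol
Conditions: Bu3SnH, AIBN (cat.), neat, 80 °C; chromatographic removal of the Z and 2-stannyl isomers
Reagents that add atoms: tributyltin hydride, CCCC[SnH](CCCC)CCCC
Why: Radical hydrostannation of the terminal alkyne under equilibrating conditions gives mainly the E-β-stannyl alkene.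

Step 20
Reactants: 31 (2E)-3-(tributylstannyl)prop-2-en-1-ol
Product: 32 (2E)-3-(tributylstannyl)prop-2-enal
Conditions: MnO2, CH2Cl2, rt
Reagents that add atoms: none
Why: Allylic oxidation with MnO2 leaves the alkenylstannane and its E geometry untouched.

Step 21
Reactants: 30 2-ethyl-6-methoxy-3,5-dimethyl-4H-pyran-4-one; 32 (2E)-3-(tributylstannyl)prop-2-enal
Product: 34 2-[(4E)-3-hydroxy-5-(tributylstannyl)pent-4-en-2-yl]-6-methoxy-3,5-dimethyl-4H-pyran-4-one, via lithium dienolate 33 (not isolated)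
Conditions: LiHMDS, THF, −78 °C; then 32, −78 °C; aq. NH4Cl
Reagents that add atoms: none
Why: Vinylogous aldol addition: deprotonation of the ethyl CH2 (γ to the pyranone carbonyl) gives the extended enolate, which adds 1,2 to the enal through its exocyclic carbon.

Step 22
Reactants: 34 2-[(4E)-3-hydroxy-5-(tributylstannyl)pent-4-en-2-yl]-6-methoxy-3,5-dimethyl-4H-pyran-4-one
Product: 36 2-methoxy-3,5-dimethyl-6-[(2E,4E)-5-(tributylstannyl)penta-2,4-dien-2-yl]-4H-pyran-4-one, via allylic mesylate 35 (not isolated)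
Conditions: MsCl, Et3N, CH2Cl2, −20 to 0 °C; then DBU, rt
Reagents that add atoms: none
Why: Mesylation and E1cB elimination through the acidic pyranone γ-CH give the conjugated diene; the E geometry of the new trisubstituted alkene (pyranone anti to the chain) is the thermodynamic one.

Step 23
Reactants: 23 4β-acetoxy-6β-(tert-butyldimethylsilyloxy)-1α-(2,2-dibromoethenyl)-2α,3α,5α-trimethylcyclohexane-3β,5β-diol; 36 2-methoxy-3,5-dimethyl-6-[(2E,4E)-5-(tributylstannyl)penta-2,4-dien-2-yl]-4H-pyran-4-one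
Product: 37 2-{(2E,4E,6Z)-6-bromo-7-[4β-acetoxy-6β-(tert-butyldimethylsilyloxy)-3β,5β-dihydroxy-2α,3α,5α-trimethylcyclohexan-1α-yl]hepta-2,4,6-trien-2-yl}-6-methoxy-3,5-dimethyl-4H-pyran-4-one
Conditions: Pd2(dba)3 (5 mol%), tri(2-furyl)phosphine (20 mol%), toluene, 80 °C
Reagents that add atoms: none
Why: Stille coupling of the 1,1-dibromoalkene occurs at the less hindered C–Br bond trans to the ring, with retention at the stannane, so the Cb–Cc bond is set trans to C1; base-free non-polar conditions suppress HBr loss to the enyne.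

Step 24
Reactants: 37 2-{(2E,4E,6Z)-6-bromo-7-[4β-acetoxy-6β-(tert-butyldimethylsilyloxy)-3β,5β-dihydroxy-2α,3α,5α-trimethylcyclohexan-1α-yl]hepta-2,4,6-trien-2-yl}-6-methoxy-3,5-dimethyl-4H-pyran-4-one
Product: 38 6-O-(tert-butyldimethylsilyl)amaurone A
Conditions: Me2Zn (5 equiv), Pd(t-Bu3P)2 (5 mol%), THF, 0 °C to rt
Reagents that add atoms: dimethylzinc, C[Zn]C
Why: Negishi methylation of the remaining Z-alkenyl bromide with retention (the bulky electron-rich phosphine avoids isomerisation of the 2-bromo-1,3-diene); acetate and pyranone are inert to the organozinc, and the two tertiary hydroxyls only consume reagent.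

Step 25
Reactants: 38 6-O-(tert-butyldimethylsilyl)amaurone A
Product: 39 amaurone A
Conditions: HF·pyridine, pyridine, THF, 0 °C to rt
Reagents that add atoms: none
Why: Buffered fluoride desilylation frees C6–OH without the acetyl migration that a basic fluoride source could trigger and leaves the triene and pyranone intact.

**Compound list**

1 | prop-2-yn-1-ol | C#CCO | starting material
2 | chelated vinylmagnesium alkoxide (not isolated) | C/C(CO[Mg]Br)=C/[Mg]Br | intermediate
3 | (2Z)-3-iodo-2-methylprop-2-en-1-ol | OC/C(C)=C\I | intermediate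
4 | but-2-yne | CC#CC | starting material
5 | 2-[(2Z)-but-2-en-2-yl]-4,4,5,5-tetramethyl-1,3,2-dioxaborolane | C/C=C(\C)B1OC(C)(C)C(C)(C)O1 | intermediate
6 | (2Z,4E)-2,4-dimethylhexa-2,4-dien-1-ol | OC/C(C)=C\C(C)=C\C | intermediate
7 | (4R)-4-benzyl-1,3-oxazolidin-2-one | O=C1N[C@H](Cc2ccccc2)CO1 | starting material
8 | bromoacetyl bromide | BrCC(Br)=O | starting material
9 | N-lithio oxazolidinone (not isolated) | [Li]N1[C@H](Cc2ccccc2)COC1=O | intermediate
10 | (4R)-4-benzyl-3-(bromoacetyl)-1,3-oxazolidin-2-one | O=C(CBr)N1[C@H](Cc2ccccc2)COC1=O | intermediate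
11 | diethyl {2-[(4R)-4-benzyl-2-oxo-1,3-oxazolidin-3-yl]-2-oxoethyl}phosphonate | CCOP(=O)(CC(=O)N1[C@H](Cc2ccccc2)COC1=O)OCC | intermediate
12 | (2Z,4E)-2,4-dimethylhexa-2,4-dienal (not isolated) | O=C/C(C)=C\C(C)=C\C | intermediate
13 | (4R)-4-benzyl-3-[(2E,4Z,6E)-4,6-dimethylocta-2,4,6-trienoyl]-1,3-oxazolidin-2-one | O=C(/C=C/C(C)=C\C(C)=C\C)N1[C@H](Cc2ccccc2)COC1=O | intermediate
14 | (4R)-4-benzyl-3-[(1S,6S)-3,5,6-trimethylcyclohexa-2,4-diene-1-carbonyl]-1,3-oxazolidin-2-one | O=C(N1[C@H](Cc2ccccc2)COC1=O)[C@@H]3[C@H](C)C(C)=CC(C)=C3 | intermediate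
15 | 3β,6β-endoperoxide of 14 | O=C(N1[C@H](Cc2ccccc2)COC1=O)[C@@H]3[C@H](C)[C@]4(C)C=C(C)[C@H]3OO4 | intermediate
16 | 3β,6β-diol (C4=C5 alkene) | O=C(N1[C@H](Cc2ccccc2)COC1=O)[C@@H]3[C@H](C)[C@@](C)(O)C=C(C)[C@H]3O | intermediate
17 | 6-O-TBS ether of 16 | O=C(N1[C@H](Cc2ccccc2)COC1=O)[C@@H]3[C@H](C)[C@@](C)(O)C=C(C)[C@H]3O[Si](C)(C)C(C)(C)C | intermediate
18 | C4,C5 β-osmate(VI) ester TMEDA complex (not isolated) | O=C(N1[C@H](Cc2ccccc2)COC1=O)[C@@H]3[C@H](C)[C@@](C)(O)[C@H]4O[Os](=O)(=O)O[C@@]4(C)[C@H]3O[Si](C)(C)C(C)(C)C.CN(C)CCN(C)C | intermediate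
19 | 3β,4β,5β-triol 6β-TBS ether imide | O=C(N1[C@H](Cc2ccccc2)COC1=O)[C@@H]3[C@H](C)[C@@](C)(O)[C@@H](O)[C@@](C)(O)[C@H]3O[Si](C)(C)C(C)(C)C | intermediate
20 | [6β-(tert-butyldimethylsilyloxy)-3β,4β,5β-trihydroxy-2α,3α,5α-trimethylcyclohexan-1α-yl]methanol | OC[C@@H]1[C@H](C)[C@@](C)(O)[C@@H](O)[C@@](C)(O)[C@H]1O[Si](C)(C)C(C)(C)C | intermediate
21 | 6β-(tert-butyldimethylsilyloxy)-3β,4β,5β-trihydroxy-2α,3α,5α-trimethylcyclohexane-1α-carbaldehyde | O=C[C@@H]1[C@H](C)[C@@](C)(O)[C@@H](O)[C@@](C)(O)[C@H]1O[Si](C)(C)C(C)(C)C | intermediate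
22 | 4β-acetoxy-6β-(tert-butyldimethylsilyloxy)-3β,5β-dihydroxy-2α,3α,5α-trimethylcyclohexane-1α-carbaldehyde | O=C[C@@H]1[C@H](C)[C@@](C)(O)[C@@H](OC(C)=O)[C@@](C)(O)[C@H]1O[Si](C)(C)C(C)(C)C | intermediate
23 | 4β-acetoxy-6β-(tert-butyldimethylsilyloxy)-1α-(2,2-dibromoethenyl)-2α,3α,5α-trimethylcyclohexane-3β,5β-diol | BrC(Br)=C[C@@H]1[C@H](C)[C@@](C)(O)[C@@H](OC(C)=O)[C@@](C)(O)[C@H]1O[Si](C)(C)C(C)(C)C | intermediate
24 | methyl 2-methyl-3-oxopentanoate | CCC(=O)C(C)C(=O)OC | starting material
25 | N-methoxy-N-methylpropanamide | CCC(=O)N(C)OC | starting material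
26 | sodium lithium dienolate of 24 (not isolated) | CC=C(O[Li])C(C)=C(O[Na])OC | intermediate
27 | methyl 2,4-dimethyl-3,5-dioxoheptanoate | CCC(=O)C(C)C(=O)C(C)C(=O)OC | intermediate
28 | 6-ethyl-4-hydroxy-3,5-dimethyl-2H-pyran-2-one | CCc1oc(=O)c(C)c(O)c1C | intermediate
29 | 6-ethyl-4-hydroxy-2-methoxy-3,5-dimethylpyrylium triflate (not isolated) | CCc1[o+]c(OC)c(C)c(O)c1C.[O-]S(=O)(=O)C(F)(F)F | intermediate
30 | 2-ethyl-6-methoxy-3,5-dimethyl-4H-pyran-4-one | CCc1oc(OC)c(C)c(=O)c1C | intermediate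
31 | (2E)-3-(tributylstannyl)prop-2-en-1-ol | CCCC[Sn](CCCC)(CCCC)/C=C/CO | intermediate
32 | (2E)-3-(tributylstannyl)prop-2-enal | CCCC[Sn](CCCC)(CCCC)/C=C/C=O | intermediate
33 | lithium dienolate of 30 (not isolated) | CC=C1OC(OC)=C(C)C(O[Li])=C1C | intermediate
34 | 2-[(4E)-3-hydroxy-5-(tributylstannyl)pent-4-en-2-yl]-6-methoxy-3,5-dimethyl-4H-pyran-4-one (diastereomer mixture) | COc1oc(C(C)C(O)/C=C/[Sn](CCCC)(CCCC)CCCC)c(C)c(=O)c1C | intermediate
35 | allylic mesylate of 34 (not isolated) | COc1oc(C(C)C(OS(C)(=O)=O)/C=C/[Sn](CCCC)(CCCC)CCCC)c(C)c(=O)c1C | intermediate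
36 | 2-methoxy-3,5-dimethyl-6-[(2E,4E)-5-(tributylstannyl)penta-2,4-dien-2-yl]-4H-pyran-4-one | COc1oc(/C(C)=C/C=C/[Sn](CCCC)(CCCC)CCCC)c(C)c(=O)c1C | intermediate
37 | (6Z)-6-bromo triene (Cb–Br in place of Cb–CH3, 6-O-TBS) | COc1oc(/C(C)=C/C=C/C(Br)=C/[C@@H]2[C@H](C)[C@@](C)(O)[C@@H](OC(C)=O)[C@@](C)(O)[C@H]2O[Si](C)(C)C(C)(C)C)c(C)c(=O)c1C | intermediate
38 | 6-O-(tert-butyldimethylsilyl)amaurone A | COc1oc(/C(C)=C/C=C/C(C)=C/[C@@H]2[C@H](C)[C@@](C)(O)[C@@H](OC(C)=O)[C@@](C)(O)[C@H]2O[Si](C)(C)C(C)(C)C)c(C)c(=O)c1C | intermediate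
39 | amaurone A | COc1oc(/C(C)=C/C=C/C(C)=C/[C@@H]2[C@H](C)[C@@](C)(O)[C@@H](OC(C)=O)[C@@](C)(O)[C@H]2O)c(C)c(=O)c1C | target

**Step count**

Total steps: 25. Longest linear sequence: 15 steps (1 → 3 → 6 → 13 → 14 → 15 → 16 → 17 → 19 → 20 → 21 → 22 → 23 → 37 → 38 → 39).

**Steps most likely to fail, with fallbacks**

Step 7 (Proposed new method). The chelate may fail to discriminate the two helical transition states, uncomplexed triene may close without facial bias, or the Lewis acid may isomerise the 4Z alkene and stop the closure. Fallback in known chemistry: starting from 13, the triene is closed by plain thermal disrotatory electrocyclisation in toluene at 60–80 °C without additive. This should give the cis-diene as two imide diastereomers, 14 and (4R)-4-benzyl-3-[(1R,6R)-3,5,6-trimethylcyclohexa-2,4-diene-1-carbonyl]-1,3-oxazolidin-2-one F1. The auxiliary then serves as a covalent resolving group: the two are separated by chromatography or crystallisation, and the route is rejoined at 14.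

Step 11. The osmium reagent may approach from the α face, or be kept away from C5 by the neighbouring silyl ether, and hydrolysis of the hindered osmate ester may be incomplete. Fallback: the order of silylation and dihydroxylation is reversed. Starting from 16, catalytic OsO4 with trimethylamine N-oxide in CH2Cl2 (two β-hydroxyls directing by hydrogen bonding, no silyl group near C5) should give the 3β,4β,5β,6β-tetraol imide F2. TBSOTf/2,6-lutidine at −78 °C then silylates C6–OH in preference to C4–OH, which lies between two quaternary carbons, and the route is rejoined at 19.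

Step 23. Oxidative addition at the hindered dibromo-olefin may be slow or unselective between the two bromides, HBr may be lost to give the enyne, or the dienylstannane may be consumed by homocoupling or protodestannylation; step 24 depends on this product. Fallback: the chain is built by carbonyl olefination and condensation instead of cross-coupling. Starting from 22, Wittig reaction with 2-(triphenylphosphoranylidene)propanal (toluene, 80 °C) gives the E-enal F3. A second Wittig reaction with (triphenylphosphoranylidene)acetaldehyde gives the E,E-dienal F4. Addition of an excess of lithium dienolate 33 (THF, −78 °C) gives the dienyl carbinol F5. MsCl/Et3N converts it into its mesylate F6, and DBU eliminates this to the triene, rejoining the route at 38.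

**Further compounds**

F1 | step 7 | (4R)-4-benzyl-3-[(1R,6R)-3,5,6-trimethylcyclohexa-2,4-diene-1-carbonyl]-1,3-oxazolidin-2-one | O=C(N1[C@H](Cc2ccccc2)COC1=O)[C@H]3[C@@H](C)C(C)=CC(C)=C3
F2 | step 11 | (4R)-4-benzyl-3-[3β,4β,5β,6β-tetrahydroxy-2α,3α,5α-trimethylcyclohexane-1α-carbonyl]-1,3-oxazolidin-2-one | O=C(N1[C@H](Cc2ccccc2)COC1=O)[C@@H]3[C@H](C)[C@@](C)(O)[C@@H](O)[C@@](C)(O)[C@H]3O
F3 | step 23 | (2E)-3-[4β-acetoxy-6β-(tert-butyldimethylsilyloxy)-3β,5β-dihydroxy-2α,3α,5α-trimethylcyclohexan-1α-yl]-2-methylprop-2-enal | O=C/C(C)=C/[C@@H]1[C@H](C)[C@@](C)(O)[C@@H](OC(C)=O)[C@@](C)(O)[C@H]1O[Si](C)(C)C(C)(C)C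
F4 | step 23 | (2E,4E)-5-[4β-acetoxy-6β-(tert-butyldimethylsilyloxy)-3β,5β-dihydroxy-2α,3α,5α-trimethylcyclohexan-1α-yl]-4-methylpenta-2,4-dienal | O=C/C=C/C(C)=C/[C@@H]1[C@H](C)[C@@](C)(O)[C@@H](OC(C)=O)[C@@](C)(O)[C@H]1O[Si](C)(C)C(C)(C)C
F5 | step 23 | dienyl carbinol (Ce–OH, Cf–H adduct of 33 and F4; diastereomer mixture) | COc1oc(C(C)C(O)/C=C/C(C)=C/[C@@H]2[C@H](C)[C@@](C)(O)[C@@H](OC(C)=O)[C@@](C)(O)[C@H]2O[Si](C)(C)C(C)(C)C)c(C)c(=O)c1C
F6 | step 23 | mesylate of F5 | COc1oc(C(C)C(OS(C)(=O)=O)/C=C/C(C)=C/[C@@H]2[C@H](C)[C@@](C)(O)[C@@H](OC(C)=O)[C@@](C)(O)[C@H]2O[Si](C)(C)C(C)(C)C)c(C)c(=O)c1C
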